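**Retrosynthetic overview**
1. Target ⇒ removal of two silyl ethers. Ring C (O1–C2 bond) ⇒ intramolecular Mitsunobu etherification of an (R)-2-aryl-3-(2-hydroxyaryl)propan-1-ol, obtained by hydride opening of an (R)-3-aryl-dihydrocoumarin.
2. Key disconnection C3–C1′: a racemic 3-bromodihydrocoumarin used as an enolonium (α-acyl cation) equivalent plus the ring B arylzinc. A nickel/pybox enantioconvergent coupling sets C3 as (R).
3. Bromolactone ⇒ 4-bromoresorcinol + acrylic acid (Friedel–Crafts/lactonisation), silylation, Stille prenylation, α-bromination.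
4. Arylzinc ⇒ 8-bromo-2,2-dimethylchromene silyl ether ⇒ 4-bromoresorcinol mono-silyl ether + 3-chloro-3-methylbut-1-yne (propargyl ether, Claisen cascade).
5. Ring order: temporary lactone ring on ring A, then dimethylpyran ring D on ring B, then (after lactone opening) ring C.

The sense of induction in step 8 cannot be read from precedent for this lactone; a first trial establishes which enantiomer of Ph-pybox gives the (R)-lactone.

**Route**

Step 1
Reactants: 1 4-bromoresorcinol; 2 acrylic acid
Product: 3 6-bromo-7-hydroxychroman-2-one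
Conditions: Amberlyst-15, toluene, reflux (Dean–Stark)
Reagents that add atoms: none
Why: Acid-resin Friedel–Crafts hydroarylation of acrylic acid at the ring carbon of 1 that is para to one hydroxyl and ortho to the other (the position between the hydroxyls is more hindered), followed by lactonisation onto the adjacent hydroxyl, is the standard entry to 7-hydroxydihydrocoumarins and places bromine at C6.

Step 2
Reactants: 3 6-bromo-7-hydroxychroman-2-one
Product: 4 6-bromo-7-[(triisopropylsilyl)oxy]chroman-2-one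
Conditions: i-Pr3SiOTf, 2,6-lutidine, CH2Cl2, 0 °C
Reagents that add atoms: triisopropylsilyl trifluoromethanesulfonate, CC(C)[Si](OS(=O)(=O)C(F)(F)F)(C(C)C)C(C)C
Why: Phenol silylation with a silyl triflate and a hindered non-nucleophilic base does not open the aryl lactone and masks O7 for the bromination, organozinc and Mitsunobu steps.

Step 3
Reactants: 4 6-bromo-7-[(triisopropylsilyl)oxy]chroman-2-one; 5 tributyl(3-methylbut-2-en-1-yl)stannane
Product: 6 6-(3-methylbut-2-en-1-yl)-7-[(triisopropylsilyl)oxy]chroman-2-one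
Conditions: Pd(PPh3)4 (5 mol%), DMF, 100 °C
Reagents that add atoms: none
Why: Stille coupling under neutral conditions leaves lactone and silyl ether intact, and reductive elimination at the less hindered allyl terminus gives the linear prenyl group.

Step 4
Reactants: 6 6-(3-methylbut-2-en-1-yl)-7-[(triisopropylsilyl)oxy]chroman-2-one
Product: 8 rac-3-bromo-6-(3-methylbut-2-en-1-yl)-7-[(triisopropylsilyl)oxy]chroman-2-one, via trimethylsilyl ketene acetal 7 (not isolated)
Conditions: LiN(SiMe3)2, Me3SiCl, THF, −78 °C; then NBS, −78 °C; cold pH 7 work-up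
Reagents that add atoms: N-bromosuccinimide, O=C1CCC(=O)N1Br
Why: The lactone enolate is trapped in situ as its silyl ketene acetal, which NBS brominates far faster than the prenyl alkene or the arene (electrophilic α-halogenation), giving the racemic α-bromolactone that serves as the enolonium equivalent.

Step 5
Reactants: 1 4-bromoresorcinol
Product: 9 2-bromo-5-[(triisopropylsilyl)oxy]phenol
Conditions: i-Pr3SiCl (1.0 equiv), imidazole, CH2Cl2, −20 to 0 °C
Reagents that add atoms: chlorotriisopropylsilane, CC(C)[Si](Cl)(C(C)C)C(C)C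
Why: Sterically controlled mono-silylation, in which the bulky silyl chloride takes the unhindered hydroxyl para to bromine in preference to the hydroxyl flanked by bromine.

Step 6
Reactants: 9 2-bromo-5-[(triisopropylsilyl)oxy]phenol; 10 3-chloro-3-methylbut-1-yne
Product: 11 [4-bromo-3-(2-methylbut-3-yn-2-yloxy)phenoxy]triisopropylsilane
Conditions: DBU, CuCl2 (1 mol%), MeCN, 0 °C
Reagents that add atoms: none
Why: Copper-catalysed propargylic substitution of the tertiary chloride etherifies the only free phenol.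

Step 7
Reactants: 11 [4-bromo-3-(2-methylbut-3-yn-2-yloxy)phenoxy]triisopropylsilane
Product: 12 8-bromo-2,2-dimethyl-5-[(triisopropylsilyl)oxy]-2H-chromene
Conditions: PhNEt2, 190 °C
Reagents that add atoms: none
Why: Aromatic propargyl Claisen rearrangement to the only free ortho carbon (between the two oxygens), then 1,5-hydrogen shift and oxa-6π electrocyclisation, closes the dimethylpyran ring and leaves bromine ortho to the ring oxygen.

Step 8
Reactants: 12 8-bromo-2,2-dimethyl-5-[(triisopropylsilyl)oxy]-2H-chromene; 8 rac-3-bromo-6-(3-methylbut-2-en-1-yl)-7-[(triisopropylsilyl)oxy]chroman-2-one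
Product: 15 (3R)-3-{2,2-dimethyl-5-[(triisopropylsilyl)oxy]-2H-chromen-8-yl}-6-(3-methylbut-2-en-1-yl)-7-[(triisopropylsilyl)oxy]chroman-2-one, via arylmagnesium bromide 13 (not isolated), via arylzinc iodide 14 (not isolated)
Conditions: Mg, LiCl, THF, 25 °C; ZnI2, 0 °C; then 8 (1.0 equiv; 14 1.3 equiv), NiCl2(dme) (10 mol%), 2,6-bis(4-phenyl-4,5-dihydrooxazol-2-yl)pyridine (Ph-pybox, 13 mol%, whichever enantiomer leads to (R)-15), dme/THF, −30 °C (dme = 1,2-dimethoxyethane)
Reagents that add atoms: none
Why: Proposed new method: the racemic α-bromolactone acts as an enolonium (α-acyl cation) equivalent, since bromine abstraction by a monovalent nickel–aryl species gives a planar C3 radical that erases the starting configuration, and its capture by the pybox-bound nickel followed by reductive elimination forms C3–C1′ under ligand control so that both enantiomers of 8 converge on (R)-15; the closest known reaction types are the nickel/pybox enantioconvergent Negishi arylation of racemic α-bromoketones with arylzinc reagents and the nickel/diamine enantioconvergent arylation of racemic α-bromo aryl esters.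

Step 9
Reactants: 15 (3R)-3-{2,2-dimethyl-5-[(triisopropylsilyl)oxy]-2H-chromen-8-yl}-6-(3-methylbut-2-en-1-yl)-7-[(triisopropylsilyl)oxy]chroman-2-one
Product: 16 (2R)-2-{2,2-dimethyl-5-[(triisopropylsilyl)oxy]-2H-chromen-8-yl}-3-{2-hydroxy-5-(3-methylbut-2-en-1-yl)-4-[(triisopropylsilyl)oxy]phenyl}propan-1-ol
Conditions: LiAlH4, THF, −40 to 0 °C
Reagents that add atoms: none
Why: Ester reduction of the unhindered aryl lactone by LiAlH4 is faster at low temperature than removal of the acidic C3–H, so the diol keeps the (R) configuration.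

Step 10
Reactants: 16 (2R)-2-{2,2-dimethyl-5-[(triisopropylsilyl)oxy]-2H-chromen-8-yl}-3-{2-hydroxy-5-(3-methylbut-2-en-1-yl)-4-[(triisopropylsilyl)oxy]phenyl}propan-1-ol
Product: 17 (3R)-3-{2,2-dimethyl-5-[(triisopropylsilyl)oxy]-2H-chromen-8-yl}-6-(3-methylbut-2-en-1-yl)-7-[(triisopropylsilyl)oxy]chromane
Conditions: PPh3, DIAD, THF, 0 °C to rt
Reagents that add atoms: none
Why: Intramolecular Mitsunobu etherification, in which the activated primary alcohol is displaced by the only free phenol in a 6-exo closure that forms O1–C2 without touching C3.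

Step 11
Reactants: 17 (3R)-3-{2,2-dimethyl-5-[(triisopropylsilyl)oxy]-2H-chromen-8-yl}-6-(3-methylbut-2-en-1-yl)-7-[(triisopropylsilyl)oxy]chromane
Product: 18 (3R)-3-(5-hydroxy-2,2-dimethyl-2H-chromen-8-yl)-6-(3-methylbut-2-en-1-yl)chroman-7-ol
Conditions: Bu4NF, AcOH, THF, 0 °C
Reagents that add atoms: none
Why: Fluoride desilylation of both aryl silyl ethers under acetic acid buffering leaves the prenyl and chromene alkenes and the C3 centre untouched.

**Compound list**
1 | 4-bromoresorcinol (4-bromobenzene-1,3-diol) | Oc1ccc(Br)c(O)c1 | starting material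
2 | acrylic acid | C=CC(=O)O | starting material
3 | 6-bromo-7-hydroxychroman-2-one | O=C1CCc2cc(Br)c(O)cc2O1 | intermediate
4 | 6-bromo-7-[(triisopropylsilyl)oxy]chroman-2-one | O=C1CCc2cc(Br)c(O[Si](C(C)C)(C(C)C)C(C)C)cc2O1 | intermediate
5 | tributyl(3-methylbut-2-en-1-yl)stannane | CC(C)=CC[Sn](CCCC)(CCCC)CCCC | starting material
6 | 6-(3-methylbut-2-en-1-yl)-7-[(triisopropylsilyl)oxy]chroman-2-one | O=C1CCc2cc(CC=C(C)C)c(O[Si](C(C)C)(C(C)C)C(C)C)cc2O1 | intermediate
7 | 6-(3-methylbut-2-en-1-yl)-7-[(triisopropylsilyl)oxy]-2-[(trimethylsilyl)oxy]-4H-chromene (silyl ketene acetal) | C[Si](C)(C)OC1=CCc2cc(CC=C(C)C)c(O[Si](C(C)C)(C(C)C)C(C)C)cc2O1 | intermediate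
8 | rac-3-bromo-6-(3-methylbut-2-en-1-yl)-7-[(triisopropylsilyl)oxy]chroman-2-one | O=C1Oc2cc(O[Si](C(C)C)(C(C)C)C(C)C)c(CC=C(C)C)cc2CC1Br | intermediate
9 | 2-bromo-5-[(triisopropylsilyl)oxy]phenol | Oc1cc(O[Si](C(C)C)(C(C)C)C(C)C)ccc1Br | intermediate
10 | 3-chloro-3-methylbut-1-yne | C#CC(C)(C)Cl | starting material
11 | [4-bromo-3-(2-methylbut-3-yn-2-yloxy)phenoxy]triisopropylsilane | C#CC(C)(C)Oc1cc(O[Si](C(C)C)(C(C)C)C(C)C)ccc1Br | intermediate
12 | 8-bromo-2,2-dimethyl-5-[(triisopropylsilyl)oxy]-2H-chromene | CC1(C)C=Cc2c(O[Si](C(C)C)(C(C)C)C(C)C)ccc(Br)c2O1 | intermediate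
13 | {2,2-dimethyl-5-[(triisopropylsilyl)oxy]-2H-chromen-8-yl}magnesium bromide | CC1(C)C=Cc2c(O[Si](C(C)C)(C(C)C)C(C)C)ccc([Mg]Br)c2O1 | intermediate
14 | {2,2-dimethyl-5-[(triisopropylsilyl)oxy]-2H-chromen-8-yl}zinc iodide | CC1(C)C=Cc2c(O[Si](C(C)C)(C(C)C)C(C)C)ccc([Zn]I)c2O1 | intermediate
15 | (3R)-3-{2,2-dimethyl-5-[(triisopropylsilyl)oxy]-2H-chromen-8-yl}-6-(3-methylbut-2-en-1-yl)-7-[(triisopropylsilyl)oxy]chroman-2-one | CC(C)=CCc1cc2c(cc1O[Si](C(C)C)(C(C)C)C(C)C)OC(=O)[C@@H](c1ccc(O[Si](C(C)C)(C(C)C)C(C)C)c3c1OC(C)(C)C=C3)C2 | intermediate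
16 | (2R)-2-{2,2-dimethyl-5-[(triisopropylsilyl)oxy]-2H-chromen-8-yl}-3-{2-hydroxy-5-(3-methylbut-2-en-1-yl)-4-[(triisopropylsilyl)oxy]phenyl}propan-1-ol | OC[C@@H](c1ccc(O[Si](C(C)C)(C(C)C)C(C)C)c2c1OC(C)(C)C=C2)Cc1cc(CC=C(C)C)c(O[Si](C(C)C)(C(C)C)C(C)C)cc1O | intermediate
17 | (3R)-3-{2,2-dimethyl-5-[(triisopropylsilyl)oxy]-2H-chromen-8-yl}-6-(3-methylbut-2-en-1-yl)-7-[(triisopropylsilyl)oxy]chromane | CC(C)=CCc1cc2c(cc1O[Si](C(C)C)(C(C)C)C(C)C)OC[C@@H](c1ccc(O[Si](C(C)C)(C(C)C)C(C)C)c3c1OC(C)(C)C=C3)C2 | intermediate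
18 | (3R)-3-(5-hydroxy-2,2-dimethyl-2H-chromen-8-yl)-6-(3-methylbut-2-en-1-yl)chroman-7-ol | CC(C)=CCc1cc2c(cc1O)OC[C@@H](c1ccc(O)c3c1OC(C)(C)C=C3)C2 | target

**Step count**
Total: 11 steps. Longest linear sequence: 8 steps (1, 2, 3, 4, 8, 9, 10, 11); steps 5–7 form the second branch, which joins at step 8.

**Steps most likely to fail, with fallbacks**

Step 8 (key coupling). The lactone substrate class is untested. Possible failures are low enantioselectivity, loss of HBr from 8 to the coumarin, and slow transmetalation of the ortho-substituted arylzinc. The fallback sets out from bromolactone 8 and arylzinc iodide 14 and comes back at 15. The two partners are coupled without stereocontrol (NiCl2(dme), 4,4′-di-tert-butyl-2,2′-bipyridine, dme/THF, 0 °C) to give the racemic 3-aryl lactone F1. LiN(SiMe3)2/Me3SiCl at −78 °C converts it into the tetrasubstituted trimethylsilyl ketene acetal F2. Catalytic enantioselective protonation (BINOL-derived chiral N-triflyl thiophosphoramide, phenol as stoichiometric proton source, toluene, low temperature) then sets C3 and gives 15. The stereocentre is thus created by proton transfer to a planar ketene acetal and not in the C–C bond formation.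

Step 4 (α-bromination). The bromolactone may lose HBr to the coumarin or over-brominate, and it may not survive isolation. The fallback sets out from lactone 6 (as its ketene acetal 7, freed from salts by filtration under argon) and from arylmagnesium bromide 13, and comes back at 15. The polarity roles are exchanged so that no bromolactone is needed. Reagent 13 is quenched with Bu3SnCl to give the arylstannane F3. Ipso-substitution with [hydroxy(tosyloxy)iodo]mesitylene (CH2Cl2, −40 °C) gives the aryl(mesityl)iodonium tosylate F4, an aryl cation equivalent. Cu(MeCN)4OTf with a chiral Ph-bisoxazoline ligand (CH2Cl2, rt) transfers the chromenyl group to ketene acetal 7 and gives 15 directly.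

Step 5 (mono-silylation). Selectivity between the two hydroxyls of 1 may be modest. The fallback sets out from 1 and 10 and comes back at 12. The order is inverted so that silylation is done when only one hydroxyl remains. Compound 1 is first etherified with 10 (DBU 1.0 equiv, CuCl2 cat., MeCN, −10 °C), relying on the greater acidity of the hydroxyl next to bromine, to give 4-bromo-3-(2-methylbut-3-yn-2-yloxy)phenol F5. Heating (PhNEt2, 190 °C) gives 8-bromo-2,2-dimethyl-2H-chromen-5-ol F6, and any ether formed at the other oxygen gives an isomeric chromene that is removed here. The single hydroxyl of F6 is then silylated (i-Pr3SiCl, imidazole, DMF) to give 12.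

**Further compounds**
F1 | step 8 | rac-3-{2,2-dimethyl-5-[(triisopropylsilyl)oxy]-2H-chromen-8-yl}-6-(3-methylbut-2-en-1-yl)-7-[(triisopropylsilyl)oxy]chroman-2-one | CC(C)=CCc1cc2c(cc1O[Si](C(C)C)(C(C)C)C(C)C)OC(=O)C(c1ccc(O[Si](C(C)C)(C(C)C)C(C)C)c3c1OC(C)(C)C=C3)C2
F2 | step 8 | 3-{2,2-dimethyl-5-[(triisopropylsilyl)oxy]-2H-chromen-8-yl}-6-(3-methylbut-2-en-1-yl)-7-[(triisopropylsilyl)oxy]-2-[(trimethylsilyl)oxy]-4H-chromene | CC(C)=CCc1cc2c(cc1O[Si](C(C)C)(C(C)C)C(C)C)OC(O[Si](C)(C)C)=C(c1ccc(O[Si](C(C)C)(C(C)C)C(C)C)c3c1OC(C)(C)C=C3)C2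
F3 | step 4 | tributyl{2,2-dimethyl-5-[(triisopropylsilyl)oxy]-2H-chromen-8-yl}stannane | CC1(C)C=Cc2c(O[Si](C(C)C)(C(C)C)C(C)C)ccc([Sn](CCCC)(CCCC)CCCC)c2O1
F4 | step 4 | {2,2-dimethyl-5-[(triisopropylsilyl)oxy]-2H-chromen-8-yl}(2,4,6-trimethylphenyl)iodonium 4-methylbenzenesulfonate | Cc1cc(C)c([I+]c2ccc(O[Si](C(C)C)(C(C)C)C(C)C)c3c2OC(C)(C)C=C3)c(C)c1.Cc1ccc(S(=O)(=O)[O-])cc1
F5 | step 5 | 4-bromo-3-(2-methylbut-3-yn-2-yloxy)phenol | C#CC(C)(C)Oc1cc(O)ccc1Br
F6 | step 5 | 8-bromo-2,2-dimethyl-2H-chromen-5-ol | CC1(C)C=Cc2c(O)ccc(Br)c2O1
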